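**Plan**

1. Retrosynthesis first removes the late functionality: the C11 methylene, the C10 carbonyl, the acetyl group and the C3–Cl/C4–Br pair go back to spiro dienone 15 (C1 ketone, C3=C4 and C8=C9 alkenes).
2. The C6–C7 bond is cut next. It joins the spiro carbon to the CMe2 carbon (two quaternary centres) and lies between the ring A C8=C9 double bond and the oxygen-bearing ring B carbon C1, so C1(=O)–C6–C7–C8=C9 is a γ,δ-unsaturated ketone, the pattern a Claisen rearrangement leaves. Rejoining the C1 oxygen to C9 gives 2-alkenyl dihydropyran 14.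
3. 14 is cut at the alkenyl C=C (Wittig) and traced through a Birch reduction to a chromane-2-carboxylate made from 1 and 2.
4. Forward: the arene that becomes ring B is present from the start, the pyran ring is annulated first, Birch reduction unmasks ring B, and ring A closes last (step 8) while the pyran opens. Ring B, then ring A, are functionalised afterwards.
5. Stereochemistry: C2 of the chromane ester (enzymatic resolution) is relayed to spiro C6 in the [3,3] shift. C1 follows by CBS reduction, the epoxide face from the C1 hydroxyl, C4 by SN2 inversion and C3 by retention through bromine participation.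

Key step: step 8

Remark on locants: all spiro compounds are numbered as spiro[5.5]undecanes with ring B = C1–C5 (C1 oxygenated), spiro carbon C6 and ring A = C7–C11 (C7 = CMe2); these locants are kept up to the target.
Assumption: the lipase in step 3 is taken to hydrolyse the (2S)-ester faster, by analogy with (S)-selective hydrolase resolutions of chromane-2-carboxylates; the configuration of recovered 8 is to be verified before use.

**Route**

Step 1
Reactants: 1 1-(2-hydroxy-4-methylphenyl)ethan-1-one; 2 diethyl oxalate
Product: 4 ethyl 7-methyl-4-oxo-4H-chromene-2-carboxylate, via diketo ester 3 (not isolated)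
Conditions: NaOEt, EtOH, reflux; then conc. HCl, EtOH, reflux
Reagents that add atoms: none
Why: Crossed Claisen condensation of the methyl ketone enolate with non-enolisable diethyl oxalate, then acid-catalysed cyclodehydration of the 1,3-diketone onto the phenol, is the standard chromone-2-carboxylate synthesis and involves no stereocentre.

Step 2
Reactants: 4 ethyl 7-methyl-4-oxo-4H-chromene-2-carboxylate
Product: 7 ethyl 7-methylchromane-2-carboxylate (racemic), via 4-oxochromane ester 5 (not isolated), via 4-hydroxychromane ester 6 (not isolated)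
Conditions: H2 (5 bar), 10% Pd/C, AcOH, cat. HClO4, 70 °C
Reagents that add atoms: none
Why: Heterogeneous catalytic hydrogenation saturates the pyranone C2=C3 bond and, in acid, reduces and hydrogenolyses the benzylic C4 carbonyl via the benzylic alcohol to CH2, as is established for chromone-2-carboxylates, with C2 formed racemic.

Step 3
Reactants: 7 ethyl 7-methylchromane-2-carboxylate (racemic)
Product: 8 ethyl (2R)-7-methylchromane-2-carboxylate
Conditions: Pseudomonas fluorescens lipase, phosphate buffer (pH 7)/MTBE, 30 °C, stopped near 55% conversion; aq. NaHCO3 extraction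
Reagents that add atoms: none
Why: Hydrolase-catalysed kinetic resolution should hydrolyse the (2S)-ester, which is removed as the acid, and leave the (2R)-ester, whose C2 centre is the only source of absolute configuration in the route.

Step 4
Reactants: 8 ethyl (2R)-7-methylchromane-2-carboxylate
Product: 9 [(2R)-7-methylchroman-2-yl]methanol
Conditions: LiAlH4, THF, 0 °C
Reagents that add atoms: none
Why: Hydride reduction of the ester to the primary alcohol does not touch the C2 stereocentre and provides a group that survives dissolving-metal conditions, unlike an ester or an allylic ether.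

Step 5
Reactants: 9 [(2R)-7-methylchroman-2-yl]methanol
Product: 10 [(2R)-7-methyl-3,4,5,8-tetrahydro-2H-chromen-2-yl]methanol
Conditions: Li, NH3 (l), THF, t-BuOH, −78 → −33 °C; then NH4Cl (s)
Reagents that add atoms: none
Why: Birch reduction of the aryl ether protonates the two unsubstituted, para-related carbons C5 and C8 and keeps the donor-substituted carbons sp2, which should give the tetrasubstituted enol ether C4a=C8a and the C6=C7 alkene regiospecifically while C2 is untouched.

Step 6
Reactants: 10 [(2R)-7-methyl-3,4,5,8-tetrahydro-2H-chromen-2-yl]methanol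
Product: 11 (2R)-7-methyl-3,4,5,8-tetrahydro-2H-chromene-2-carbaldehyde
Conditions: SO3·pyridine, DMSO, i-Pr2NEt, CH2Cl2, 0 °C
Reagents that add atoms: none
Why: Parikh–Doering oxidation uses activated DMSO with an amine base and no acid, so the primary alcohol should reach the aldehyde without hydrolysis of the enol ether, conjugation of the skipped diene or epimerisation of the α-alkoxy centre.

Step 7
Reactants: 11 (2R)-7-methyl-3,4,5,8-tetrahydro-2H-chromene-2-carbaldehyde; 12 isopropyltriphenylphosphonium iodide
Product: 14 (2R)-7-methyl-2-(2-methylprop-1-en-1-yl)-3,4,5,8-tetrahydro-2H-chromene, via isopropylidenetriphenylphosphorane 13 (not isolated)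
Conditions: 12, n-BuLi, THF, 0 °C; then 11, −78 °C → rt
Reagents that add atoms: none
Why: Wittig olefination with the non-stabilised isopropylidene ylide at low temperature should convert the aldehyde into the trisubstituted alkene (two identical methyls, no E/Z issue) faster than the α-alkoxy aldehyde can enolise.

Step 8
Reactants: 14 (2R)-7-methyl-2-(2-methylprop-1-en-1-yl)-3,4,5,8-tetrahydro-2H-chromene
Product: 15 (6R)-3,7,7-trimethylspiro[5.5]undeca-3,8-dien-1-one
Conditions: o-xylene (degassed), Et3N (0.1 equiv), sealed base-washed tube, 200 °C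
Reagents that add atoms: none
Why: Heating should trigger a concerted [3,3]-sigmatropic (Claisen) shift of the allyl vinyl ether C4a=C8a–O1–C2–CH=CMe2, in which the C4a–CMe2 bond forms as the O1–C2 bond breaks, the enol ether becomes the C1 ketone and the allyl unit becomes the cis C8=C9 alkene. The closest known reaction type is the thermal Claisen ring contraction of 2-alkenyl-3,4-dihydro-2H-pyrans to 4-acylcyclohexenes. Ring A closes as a six-membered carbocycle by pericyclic C–C bond formation through a boat transition state, because the C3–C4 bridge ties both termini into a bicyclo[2.2.2]-like array; it is a ring contraction of the oxacycle, not a polar exo or endo cyclisation. The new stereocentre, spiro C6, is controlled only by pyran C2: the tethered alkenyl group can reach only the enol ether face on which it stands, so (2R) is relayed suprafacially to (6R). The step needs the [3,3] path to win over C2–O heterolysis with [1,3] recombination, enol ether hydrolysis and isomerisation or aromatisation of the skipped diene, which the neutral, amine-buffered, oxygen-free medium and the intramolecular geometry should secure; the symmetrical CMe2 terminus removes any alkene-geometry issue.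

Step 9
Reactants: 15 (6R)-3,7,7-trimethylspiro[5.5]undeca-3,8-dien-1-one
Product: 16 (1S,6R)-3,7,7-trimethylspiro[5.5]undeca-3,8-dien-1-ol
Conditions: (R)-Me-CBS oxazaborolidine (0.2 equiv), catecholborane, toluene, −40 → −20 °C; MeOH, then 1 M NaOH wash
Reagents that add atoms: none
Why: Corey–Bakshi–Shibata reduction binds the carbonyl anti to the quaternary spiro carbon and should deliver hydride to give the (1S)-carbinol, the same face that axial attack anti to the pseudo-axial C11 methylene favours, while catecholborane leaves both alkenes untouched and the non-basic medium avoids conjugation of the β,γ-enone.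

Step 10
Reactants: 16 (1S,6R)-3,7,7-trimethylspiro[5.5]undeca-3,8-dien-1-ol
Product: 17 (1S,3R,4S,6R)-3,4-epoxy-3,7,7-trimethylspiro[5.5]undec-8-en-1-ol (epoxide oxygen cis to the C1 hydroxyl)
Conditions: VO(acac)2 (5 mol%), t-BuOOH (decane), toluene, rt
Reagents that add atoms: tert-butyl hydroperoxide, CC(C)(C)OO
Why: In this vanadium-catalysed hydroxyl-directed epoxidation the vanadate ester of the homoallylic C1–OH should deliver oxygen to the C3=C4 bond on the hydroxyl face, and the trisubstituted homoallylic alkene should react in preference to the hindered, more remote ring A alkene.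

Step 11
Reactants: 17 (1S,3R,4S,6R)-3,4-epoxy-3,7,7-trimethylspiro[5.5]undec-8-en-1-ol
Product: 18 (1S,3R,4S,6R)-3,4-epoxy-3,7,7-trimethylspiro[5.5]undec-8-en-1-yl acetate
Conditions: Ac2O, pyridine, DMAP (cat.), CH2Cl2, rt
Reagents that add atoms: acetic anhydride, CC(=O)OC(C)=O
Why: DMAP-catalysed acetylation of the secondary alcohol installs the acetate of the target early, so that the tertiary hydroxyl formed next is the only free one, and the epoxide is inert to these conditions.

Step 12
Reactants: 18 (1S,3R,4S,6R)-3,4-epoxy-3,7,7-trimethylspiro[5.5]undec-8-en-1-yl acetate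
Product: 19 (1S,3R,4R,6R)-4-bromo-3-hydroxy-3,7,7-trimethylspiro[5.5]undec-8-en-1-yl acetate
Conditions: Li2NiBr4, THF, 0 °C → rt; pH 7 buffer
Reagents that add atoms: dilithium tetrabromonickelate, [Li+].[Li+].[Ni+2].[Br-].[Br-].[Br-].[Br-]
Why: Li2NiBr4 is a non-acidic bromide source that opens epoxides by SN2 attack at the less substituted carbon, so bromide should enter C4 with inversion (anti to the epoxide oxygen and the C1 acetate) while the tertiary C3–OH keeps the configuration set in step 10.

Step 13
Reactants: 19 (1S,3R,4R,6R)-4-bromo-3-hydroxy-3,7,7-trimethylspiro[5.5]undec-8-en-1-yl acetate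
Product: 21 (1S,3R,4R,6R)-4-bromo-3-chloro-3,7,7-trimethylspiro[5.5]undec-8-en-1-yl acetate, via tertiary chlorosulfite 20 (not isolated)
Conditions: SOCl2, CH2Cl2, −20 °C → rt, no amine base
Reagents that add atoms: thionyl chloride, O=S(Cl)Cl
Why: Without base the tertiary chlorosulfite ionises, the vicinal bromine shields or bridges the cation on its own face and chloride collapses onto C3 from the face the oxygen left (neighbouring-bromine participation together with SNi-type ion-pair return), which should give the tertiary chloride with retention and hence the trans bromochloride.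

Step 14
Reactants: 21 (1S,3R,4R,6R)-4-bromo-3-chloro-3,7,7-trimethylspiro[5.5]undec-8-en-1-yl acetate
Product: 23 (1S,3R,4R,6R)-4-bromo-3-chloro-3,7,7-trimethyl-10-oxospiro[5.5]undec-8-en-1-yl acetate, via allylic tert-butyl peroxide 22 (not isolated)
Conditions: Rh2(cap)4 (dirhodium tetrakis(caprolactamate), 1 mol%), t-BuOOH (70% aq.), ClCH2CH2Cl, 40 °C
Reagents that add atoms: tert-butyl hydroperoxide, CC(C)(C)OO
Why: In this radical allylic oxidation the tert-butylperoxyl radical abstracts hydrogen from C10, the only allylic C–H position of the ring A alkene because C7 is quaternary, the allyl radical is trapped at that less hindered terminus and the mixed peroxide collapses (Kornblum–DeLaMare type) to the enone without touching any stereocentre.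

Step 15
Reactants: 23 (1S,3R,4R,6R)-4-bromo-3-chloro-3,7,7-trimethyl-10-oxospiro[5.5]undec-8-en-1-yl acetate
Product: 25 (1S,3R,4R,6S)-4-bromo-3-chloro-11-[(dimethylamino)methyl]-3,7,7-trimethyl-10-oxospiro[5.5]undec-8-en-1-yl acetate (C11 epimers), via trimethylsilyl dienol ether 24 (not isolated)
Conditions: TMSOTf, Et3N, CH2Cl2, 0 °C; then Eschenmoser's salt, rt; aq. NaHCO3
Reagents that add atoms: Eschenmoser's salt (N,N-dimethylmethyleneiminium iodide), C=[N+](C)C.[I-]
Why: Soft enolisation can occur only towards C11 (C9 is vinylic, C7 quaternary), and the resulting 2-silyloxy diene should undergo a Mukaiyama–Mannich reaction with the iminium salt at C11 without strong base, sparing the acetate and both halides, the new C11 centre being of no consequence (the spiro descriptor changes to S only because C11 gains CIP rank).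

Step 16
Reactants: 25 (1S,3R,4R,6S)-4-bromo-3-chloro-11-[(dimethylamino)methyl]-3,7,7-trimethyl-10-oxospiro[5.5]undec-8-en-1-yl acetate
Product: 27 (1S,3R,4R,6R)-4-bromo-3-chloro-3,7,7-trimethyl-11-methylidene-10-oxospiro[5.5]undec-8-en-1-yl acetate (CNP0161807.1), via trimethylammonium iodide 26 (not isolated)
Conditions: MeI, CH2Cl2/Et2O, rt; then sat. aq. NaHCO3, CH2Cl2, rt
Reagents that add atoms: none
Why: Quaternisation of the amine and Hofmann-type (E1cB) elimination of trimethylamine from the β-ammonio ketone under mild base should give the exocyclic methylene enone and remove the C11 stereocentre.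

**Compound list**

1 | 1-(2-hydroxy-4-methylphenyl)ethan-1-one | CC(=O)c1ccc(C)cc1O | starting material
2 | diethyl oxalate | CCOC(=O)C(=O)OCC | starting material
3 | ethyl 4-(2-hydroxy-4-methylphenyl)-2,4-dioxobutanoate | CCOC(=O)C(=O)CC(=O)c1ccc(C)cc1O | intermediate (not isolated)
4 | ethyl 7-methyl-4-oxo-4H-chromene-2-carboxylate | CCOC(=O)c1cc(=O)c2ccc(C)cc2o1 | intermediate
5 | ethyl 7-methyl-4-oxochromane-2-carboxylate (racemic) | CCOC(=O)C1CC(=O)c2ccc(C)cc2O1 | intermediate (not isolated)
6 | ethyl 4-hydroxy-7-methylchromane-2-carboxylate (stereoisomer mixture) | CCOC(=O)C1CC(O)c2ccc(C)cc2O1 | intermediate (not isolated)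
7 | ethyl 7-methylchromane-2-carboxylate (racemic) | CCOC(=O)C1CCc2ccc(C)cc2O1 | intermediate
8 | ethyl (2R)-7-methylchromane-2-carboxylate | CCOC(=O)[C@H]1CCc2ccc(C)cc2O1 | intermediate
9 | [(2R)-7-methylchroman-2-yl]methanol | OC[C@H]1CCc2ccc(C)cc2O1 | intermediate
10 | [(2R)-7-methyl-3,4,5,8-tetrahydro-2H-chromen-2-yl]methanol | OC[C@H]1CCC2=C(O1)CC(C)=CC2 | intermediate
11 | (2R)-7-methyl-3,4,5,8-tetrahydro-2H-chromene-2-carbaldehyde | O=C[C@H]1CCC2=C(O1)CC(C)=CC2 | intermediate
12 | isopropyltriphenylphosphonium iodide | CC(C)[P+](c1ccccc1)(c1ccccc1)c1ccccc1.[I-] | starting material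
13 | isopropylidenetriphenylphosphorane | CC(C)=P(c1ccccc1)(c1ccccc1)c1ccccc1 | intermediate (not isolated)
14 | (2R)-7-methyl-2-(2-methylprop-1-en-1-yl)-3,4,5,8-tetrahydro-2H-chromene | CC(C)=C[C@H]1CCC2=C(O1)CC(C)=CC2 | intermediate
15 | (6R)-3,7,7-trimethylspiro[5.5]undeca-3,8-dien-1-one | CC1(C)C=CCC[C@@]12CC=C(C)CC2=O | intermediate
16 | (1S,6R)-3,7,7-trimethylspiro[5.5]undeca-3,8-dien-1-ol | CC1(C)C=CCC[C@@]12CC=C(C)C[C@@H]2O | intermediate
17 | (1S,3R,4S,6R)-3,4-epoxy-3,7,7-trimethylspiro[5.5]undec-8-en-1-ol | CC1(C)C=CCC[C@@]12C[C@@H]3O[C@]3(C)C[C@@H]2O | intermediate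
18 | (1S,3R,4S,6R)-3,4-epoxy-3,7,7-trimethylspiro[5.5]undec-8-en-1-yl acetate | CC1(C)C=CCC[C@@]12C[C@@H]3O[C@]3(C)C[C@@H]2OC(C)=O | intermediate
19 | (1S,3R,4R,6R)-4-bromo-3-hydroxy-3,7,7-trimethylspiro[5.5]undec-8-en-1-yl acetate | CC1(C)C=CCC[C@@]12C[C@@H](Br)[C@](C)(O)C[C@@H]2OC(C)=O | intermediate
20 | (1S,3R,4R,6R)-4-bromo-3-(chlorosulfinyloxy)-3,7,7-trimethylspiro[5.5]undec-8-en-1-yl acetate | CC1(C)C=CCC[C@@]12C[C@@H](Br)[C@](C)(OS(Cl)=O)C[C@@H]2OC(C)=O | intermediate (not isolated)
21 | (1S,3R,4R,6R)-4-bromo-3-chloro-3,7,7-trimethylspiro[5.5]undec-8-en-1-yl acetate | CC1(C)C=CCC[C@@]12C[C@@H](Br)[C@](C)(Cl)C[C@@H]2OC(C)=O | intermediate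
22 | (1S,3R,4R,6R)-4-bromo-10-(tert-butylperoxy)-3-chloro-3,7,7-trimethylspiro[5.5]undec-8-en-1-yl acetate (C10 epimers) | CC1(C)C=CC(OOC(C)(C)C)C[C@@]12C[C@@H](Br)[C@](C)(Cl)C[C@@H]2OC(C)=O | intermediate (not isolated)
23 | (1S,3R,4R,6R)-4-bromo-3-chloro-3,7,7-trimethyl-10-oxospiro[5.5]undec-8-en-1-yl acetate | CC1(C)C=CC(=O)C[C@@]12C[C@@H](Br)[C@](C)(Cl)C[C@@H]2OC(C)=O | intermediate
24 | (1S,3R,4R,6S)-4-bromo-3-chloro-3,7,7-trimethyl-10-(trimethylsilyloxy)spiro[5.5]undeca-8,10-dien-1-yl acetate | CC1(C)C=CC(O[Si](C)(C)C)=C[C@@]12C[C@@H](Br)[C@](C)(Cl)C[C@@H]2OC(C)=O | intermediate (not isolated)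
25 | (1S,3R,4R,6S)-4-bromo-3-chloro-11-[(dimethylamino)methyl]-3,7,7-trimethyl-10-oxospiro[5.5]undec-8-en-1-yl acetate (C11 epimers) | CC1(C)C=CC(=O)C(CN(C)C)[C@@]12C[C@@H](Br)[C@](C)(Cl)C[C@@H]2OC(C)=O | intermediate
26 | {(1S,3R,4R,6S)-1-acetoxy-4-bromo-3-chloro-3,7,7-trimethyl-10-oxospiro[5.5]undec-8-en-11-yl}methyl-trimethylammonium iodide (C11 epimers) | CC1(C)C=CC(=O)C(C[N+](C)(C)C)[C@@]12C[C@@H](Br)[C@](C)(Cl)C[C@@H]2OC(C)=O.[I-] | intermediate (not isolated)
27 | (1S,3R,4R,6R)-4-bromo-3-chloro-3,7,7-trimethyl-11-methylidene-10-oxospiro[5.5]undec-8-en-1-yl acetate | C=C1C(=O)C=CC(C)(C)[C@]12C[C@@H](Br)[C@](C)(Cl)C[C@@H]2OC(C)=O | target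

**Step count and risks**

Total step count: 16. Longest linear sequence: 16 steps (1 → 27); 2 and 12 are commercial reagents brought in at steps 1 and 7.

Steps most likely to fail:

1. Step 12, loss of regiocontrol in the epoxide opening. The half-chair of ring B that keeps C7 equatorial opens trans-diaxially at the tertiary carbon C3, so bromide attack at C4 must pass through a twist-boat-like transition state. Attack at C3, or Lewis-acid rearrangement of the epoxide to a carbonyl compound, may therefore compete. Fallback, from 18 and returning at 21: the opposite regiochemistry is used on purpose. Aqueous HBr in Et2O at −20 °C should open the epoxide at C3 in the Markovnikov, trans-diaxial sense to give (1S,3S,4S,6R)-3-bromo-4-hydroxy-3,7,7-trimethylspiro[5.5]undec-8-en-1-yl acetate F1. Tf2O and pyridine at −40 °C would convert its secondary hydroxyl into (1S,3S,4S,6R)-3-bromo-3,7,7-trimethyl-4-(trifluoromethanesulfonyloxy)spiro[5.5]undec-8-en-1-yl acetate F2, in which the C3 bromine is anti-periplanar to the leaving group. With Bu4NCl the bromine should migrate to C4 through the same bromonium ion as in step 13 and chloride should open it at the tertiary carbon, giving 21 and bypassing 19 and 20.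

2. Step 13, elimination or bromine shift during ionisation at C3. The β-bromine slows ionisation of the equatorial tertiary chlorosulfite, so loss of a proton to an alkene, or chloride capture at C4 after a 1,2-bromine shift, may overtake substitution with retention. Fallback, from 16 and returning at 21: acetylation (Ac2O, pyridine, DMAP) would give (1S,6R)-3,7,7-trimethylspiro[5.5]undeca-3,8-dien-1-yl acetate F3. Direct bromochlorination of its more electron-rich ring B alkene (N-bromosuccinimide, Et4NCl, CH2Cl2, −78 °C) should add bromine to C4 and chloride to C3 in the anti, Markovnikov sense. The face is then set by reversible bromonium formation anti to the pseudo-axial C11 methylene rather than by an epoxide, and diastereomers would have to be separated.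

3. Step 8, thermal stress before the hindered quaternary–quaternary bond forms. At the temperature needed, heterolysis of the allylic C2–O bond (stepwise [1,3] recombination, erosion of chirality transfer) or conjugation and aromatisation of the cyclohexa-1,4-diene may compete. Fallback, from 14 and returning at 15: a Lewis-acid-accelerated rearrangement with Al(i-Bu)3 in CH2Cl2 at −78 °C → rt, in which the aluminium-bound ketone is reduced in situ by β-hydride transfer, should give (6R)-3,7,7-trimethylspiro[5.5]undeca-3,8-dien-1-ol F4 as a mixture of C1 epimers. Dess–Martin periodinane with NaHCO3 in CH2Cl2 would oxidise it to 15.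

**Further compounds**

F1 | step 12 | (1S,3S,4S,6R)-3-bromo-4-hydroxy-3,7,7-trimethylspiro[5.5]undec-8-en-1-yl acetate | CC1(C)C=CCC[C@@]12C[C@H](O)[C@@](C)(Br)C[C@@H]2OC(C)=O
F2 | step 12 | (1S,3S,4S,6R)-3-bromo-3,7,7-trimethyl-4-(trifluoromethanesulfonyloxy)spiro[5.5]undec-8-en-1-yl acetate | CC1(C)C=CCC[C@@]12C[C@H](OS(=O)(=O)C(F)(F)F)[C@@](C)(Br)C[C@@H]2OC(C)=O
F3 | step 13 | (1S,6R)-3,7,7-trimethylspiro[5.5]undeca-3,8-dien-1-yl acetate | CC1(C)C=CCC[C@@]12CC=C(C)C[C@@H]2OC(C)=O
F4 | step 8 | (6R)-3,7,7-trimethylspiro[5.5]undeca-3,8-dien-1-ol (C1 epimers) | CC1(C)C=CCC[C@@]12CC=C(C)CC2O
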